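## Retrosynthetic overview

1. The ten-membered ring is closed last at C1–C10 by a Ni/Cr-catalysed Nozaki–Hiyama–Kishi coupling of a (Z)-alkenyl iodide with the C1 aldehyde; this also liberates the free C1–OH, so no protecting group remains.
2. The seco chain comes from a West alcohol (C1–C6) and an East allylic carbonate (C7–C14 with C11–C13), joined at C6–C7 by an iridium-catalysed transfer-hydrogenative 2-(methoxycarbonyl)allylation from the carbinol C–H level; the cis α-methylene-γ-lactone closes in the same flask.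
3. West: (Z)-3-iodobut-2-en-1-ol (from but-2-yn-1-ol) plus 3-(PMB-oxy)propanal by asymmetric NHK coupling (C3–C4), then acetate.
4. East: (R)-solketal → (Z)-iodoalkene → α-silyloxy aldehyde, plus methyl propiolate by vinylalumination → allylic carbonate; the angelate is put on after the union.
5. Ring order: lactone (step 15), then carbocycle (step 20).

Assumption: germacranolide locants are used (C1 carbinol, C3 acetate, C4=C5 with C15 methyl, C6 lactone carbinol, C7, C8 angelate, C9=C10 with C14 methyl, C11=C13 methylene, C12 carbonyl; target = 1S,3S,4Z,6R,7R,8R,9Z), 1,10-seco compounds keep these locants with iodine on C10, and in steps 5, 15 and 20 whichever ligand antipode gives the drawn configuration is meant.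

## Route

Step 1
Reactants: 1 but-2-yn-1-ol
Product: 3 (Z)-3-iodobut-2-en-1-ol, via cyclic alkenylaluminate 2 (not isolated)
Conditions: NaAlH2(OCH2CH2OMe)2, THF, 0 °C to rt; then I2, THF, −78 to 0 °C
Reagents that add atoms: iodine, II; sodium bis(2-methoxyethoxy)aluminium dihydride, [Na+].[AlH2-](OCCOC)OCCOC (its atoms stay in 2 only)
Why: Hydroxyl-directed trans-hydroalumination of the propargylic alcohol puts Al on C3 and H on C2 anti (five-membered alkoxyaluminate 2), and iodinolysis with retention gives only the Z iodide (Red-Al reduction–iodination).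

Step 2
Reactants: 3 (Z)-3-iodobut-2-en-1-ol
Product: 4 (Z)-tert-butyl[(3-iodobut-2-en-1-yl)oxy]dimethylsilane
Conditions: TBSCl, imidazole, DMF, 0 °C to rt
Reagents that add atoms: tert-butyldimethylsilyl chloride, CC(C)(C)[Si](C)(C)Cl
Why: Standard silylation of a primary alcohol; no stereocentre is involved.

Step 3
Reactants: 5 propane-1,3-diol
Product: 6 3-[(4-methoxybenzyl)oxy]propan-1-ol
Conditions: NaH (1.0 equiv), THF, 0 °C; PMBCl, n-Bu4NI (cat.), rt
Reagents that add atoms: 4-methoxybenzyl chloride, COc1ccc(CCl)cc1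
Why: Williamson mono-etherification of a symmetrical diol with one equivalent of base gives the mono-ether.

Step 4
Reactants: 6 3-[(4-methoxybenzyl)oxy]propan-1-ol
Product: 7 3-[(4-methoxybenzyl)oxy]propanal
Conditions: TEMPO (cat.), PhI(OAc)2, CH2Cl2, rt
Reagents that add atoms: none
Why: TEMPO/PhI(OAc)2 oxidation stops at the aldehyde and leaves the PMB ether untouched.

Step 5
Reactants: 4 (Z)-tert-butyl[(3-iodobut-2-en-1-yl)oxy]dimethylsilane; 7 3-[(4-methoxybenzyl)oxy]propanal
Product: 8 (3S,4Z)-6-[(tert-butyldimethylsilyl)oxy]-1-[(4-methoxybenzyl)oxy]-4-methylhex-4-en-3-ol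
Conditions: CrCl2 (10 mol%), 4-isopropyloxazolinyl aryl methanesulfonamide ligand (Kishi type, 11 mol%, the enantiomer that gives 3S), Et3N (20 mol%), NiCl2·(2,9-dimethyl-1,10-phenanthroline) (2 mol%), Mn powder, Cp2ZrCl2, LiCl, MeCN, rt
Reagents that add atoms: none
Why: Catalytic asymmetric Nozaki–Hiyama–Kishi coupling, in which zerovalent nickel inserts into the C–I bond with retention of the Z geometry and the derived alkenyl trivalent chromium species, held by the chiral sulfonamide, adds to one aldehyde face to set C3 as S.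

Step 6
Reactants: 8 (3S,4Z)-6-[(tert-butyldimethylsilyl)oxy]-1-[(4-methoxybenzyl)oxy]-4-methylhex-4-en-3-ol
Product: 9 (3S,4Z)-6-[(tert-butyldimethylsilyl)oxy]-1-[(4-methoxybenzyl)oxy]-4-methylhex-4-en-3-yl acetate
Conditions: Ac2O, pyridine, DMAP (cat.), CH2Cl2, 0 °C to rt
Reagents that add atoms: acetic anhydride, CC(=O)OC(C)=O
Why: DMAP-catalysed acetylation of the secondary allylic alcohol leaves the configuration untouched.

Step 7
Reactants: 9 (3S,4Z)-6-[(tert-butyldimethylsilyl)oxy]-1-[(4-methoxybenzyl)oxy]-4-methylhex-4-en-3-yl acetate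
Product: 10 (3S,4Z)-6-hydroxy-1-[(4-methoxybenzyl)oxy]-4-methylhex-4-en-3-yl acetate
Conditions: HF·pyridine, pyridine, THF, 0 °C
Reagents that add atoms: none
Why: Buffered HF·pyridine cleaves the primary allylic TBS ether without touching acetate or PMB and without the base-induced acetyl shift that fluoride salts could cause.

Step 8
Reactants: 11 (R)-(2,2-dimethyl-1,3-dioxolan-4-yl)methanol [(R)-solketal]
Product: 12 (S)-2,2-dimethyl-1,3-dioxolane-4-carbaldehyde
Conditions: TEMPO (cat.), PhI(OAc)2, CH2Cl2, rt; used crude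
Reagents that add atoms: none
Why: Near-neutral TEMPO oxidation of the primary alcohol does not epimerise the α-stereocentre (the descriptor changes only through priorities).

Step 9
Reactants: 12 (S)-2,2-dimethyl-1,3-dioxolane-4-carbaldehyde
Product: 13 (R)-4-[(Z)-2-iodoprop-1-en-1-yl]-2,2-dimethyl-1,3-dioxolane
Conditions: EtPPh3I, n-BuLi, THF, rt; I2, −78 °C; NaN(SiMe3)2, −78 to −20 °C; then 12, −78 °C to rt
Reagents that add atoms: ethyltriphenylphosphonium iodide, CC[P+](c1ccccc1)(c1ccccc1)c1ccccc1.[I-]; iodine, II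
Why: The Wittig reaction of the α-iodo ylide (Stork–Zhao type) is kinetically Z-selective (iodine cis to the chain) and at −78 °C does not epimerise the α-alkoxy aldehyde.

Step 10
Reactants: 13 (R)-4-[(Z)-2-iodoprop-1-en-1-yl]-2,2-dimethyl-1,3-dioxolane
Product: 14 (2R,3Z)-4-iodopent-3-ene-1,2-diol
Conditions: AcOH/H2O (4:1), 40 °C
Reagents that add atoms: none
Why: Mild acid hydrolysis of the isopropylidene acetal leaves the alkenyl iodide and the stereocentre untouched.

Step 11
Reactants: 14 (2R,3Z)-4-iodopent-3-ene-1,2-diol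
Product: 15 (2R,3Z)-4-iodo-1,2-bis(triethylsilyloxy)pent-3-ene
Conditions: Et3SiCl, imidazole, DMAP (cat.), DMF, 0 °C to rt
Reagents that add atoms: triethylsilyl chloride, CC[Si](CC)(CC)Cl
Why: Exhaustive silylation of both hydroxyls sets up the selective oxidation of the primary one.

Step 12
Reactants: 15 (2R,3Z)-4-iodo-1,2-bis(triethylsilyloxy)pent-3-ene
Product: 16 (2R,3Z)-4-iodo-2-(triethylsilyloxy)pent-3-enal
Conditions: (COCl)2, DMSO, CH2Cl2, −78 to −40 °C; Et3N, −78 to 0 °C; used at once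
Reagents that add atoms: none
Why: Under Swern conditions the activated DMSO cleaves only the unhindered primary TES ether and oxidises it in the same flask, while the secondary TES ether stays on (selective Swern oxidation of primary silyl ethers).

Step 13
Reactants: 16 (2R,3Z)-4-iodo-2-(triethylsilyloxy)pent-3-enal; 17 methyl prop-2-ynoate
Product: 19 methyl 2-[(2R,3Z)-1-hydroxy-4-iodo-2-(triethylsilyloxy)pent-3-en-1-yl]prop-2-enoate (both C7 epimers), via methyl 2-(diisobutylalumanyl)prop-2-enoate 18 (not isolated)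
Conditions: i-Bu2AlH, N-methylmorpholine N-oxide, THF, 0 °C; then 16, 0 °C to rt
Reagents that add atoms: diisobutylaluminium hydride, CC(C)C[AlH]CC(C)C (its atoms stay in 18 only)
Why: Hydroalumination of the propiolate gives the non-basic α-aluminoacrylate 18, which adds to the aldehyde without epimerising C8 (vinylalumination route to Morita–Baylis–Hillman-type adducts); the C7 epimer mixture is irrelevant because C7 becomes part of a π-allyl in step 15.

Step 14
Reactants: 19 methyl 2-[(2R,3Z)-1-hydroxy-4-iodo-2-(triethylsilyloxy)pent-3-en-1-yl]prop-2-enoate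
Product: 20 methyl 2-[(2R,3Z)-1-(tert-butoxycarbonyloxy)-4-iodo-2-(triethylsilyloxy)pent-3-en-1-yl]prop-2-enoate (both C7 epimers)
Conditions: Boc2O, DMAP (cat.), CH2Cl2, 0 °C
Reagents that add atoms: di-tert-butyl dicarbonate, CC(C)(C)OC(=O)OC(=O)OC(C)(C)C
Why: DMAP-catalysed carbonate formation on the secondary allylic alcohol gives the activated allyl donor.

Step 15
Reactants: 10 (3S,4Z)-6-hydroxy-1-[(4-methoxybenzyl)oxy]-4-methylhex-4-en-3-yl acetate; 20 methyl 2-[(2R,3Z)-1-(tert-butoxycarbonyloxy)-4-iodo-2-(triethylsilyloxy)pent-3-en-1-yl]prop-2-enoate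
Product: 22 (3S,4Z,6R,7R,8S,9Z)-3-acetoxy-10-iodo-1-(4-methoxybenzyloxy)-8-(triethylsilyloxy)-1,10-secogermacra-4,9,11(13)-trien-6,12-olide, via seco hydroxy ester 21 (not isolated)
Conditions: [Ir(cod)Cl]2 (2.5 mol%), SEGPHOS (5 mol%, antipode chosen for the 6R configuration), 4-chloro-3-nitrobenzoic acid (10 mol%), Cs2CO3 (20 mol%), THF, 60 °C; then PPTS (cat.), CH2Cl2, rt
Reagents that add atoms: none
Why: Proposed new method: the cyclometalated trivalent iridium C,O-benzoate dehydrogenates the allylic alcohol 10 to the (Z)-enal at the metal (carbinol C–H cleavage by β-hydride elimination), the monovalent iridium so formed ionises either epimer of carbonate 20 to one 1-substituted 2-(methoxycarbonyl)-π-allyl complex, and its σ-allyl form (Ir on C13, C8 cis to CH2Ir) adds to the enal at C7 through a closed chair to give the 6,7-syn adduct 21, with C6 set by the ligand and C7 formed anti to the C8 silyloxy group (matched substrate control), after which 21 lactonises to the cis lactone; the closest known reactions are the iridium-catalysed transfer-hydrogenative 2-(alkoxycarbonyl)allylation of primary alcohols with unsubstituted acrylate-derived donors and the related crotylation with α-methylallyl acetate, here extended to a 1-substituted donor carrying a stereocentre.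

Step 16
Reactants: 22 (3S,4Z,6R,7R,8S,9Z)-3-acetoxy-10-iodo-1-(4-methoxybenzyloxy)-8-(triethylsilyloxy)-1,10-secogermacra-4,9,11(13)-trien-6,12-olide
Product: 23 (3S,4Z,6R,7S,8S,9Z)-3-acetoxy-8-hydroxy-10-iodo-1-(4-methoxybenzyloxy)-1,10-secogermacra-4,9,11(13)-trien-6,12-olide
Conditions: HF·pyridine, pyridine, THF, 0 °C
Reagents that add atoms: none
Why: HF·pyridine removes the secondary TES ether while PMB, acetate, lactone and alkenyl iodide stay (C7 becomes S by priority change only).

Step 17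
Reactants: 23 (3S,4Z,6R,7S,8S,9Z)-3-acetoxy-8-hydroxy-10-iodo-1-(4-methoxybenzyloxy)-1,10-secogermacra-4,9,11(13)-trien-6,12-olide; 24 angelic acid [(Z)-2-methylbut-2-enoic acid]
Product: 26 (3S,4Z,6R,7R,8S,9Z)-3-acetoxy-8-angeloyloxy-10-iodo-1-(4-methoxybenzyloxy)-1,10-secogermacra-4,9,11(13)-trien-6,12-olide, via angelic 2,4,6-trichlorobenzoic anhydride 25 (not isolated)
Conditions: 24, 2,4,6-trichlorobenzoyl chloride, Et3N, toluene, rt; then 23, toluene, 75 °C
Reagents that add atoms: 2,4,6-trichlorobenzoyl chloride, O=C(Cl)c1c(Cl)cc(Cl)cc1Cl (its atoms stay in 25 only)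
Why: Yamaguchi-type acylation through mixed anhydride 25 is the established way to make angelates without Z to E isomerisation, because neither a free acid chloride nor a nucleophilic catalyst is present.

Step 18
Reactants: 26 (3S,4Z,6R,7R,8S,9Z)-3-acetoxy-8-angeloyloxy-10-iodo-1-(4-methoxybenzyloxy)-1,10-secogermacra-4,9,11(13)-trien-6,12-olide
Product: 27 (3S,4Z,6R,7R,8S,9Z)-3-acetoxy-8-angeloyloxy-1-hydroxy-10-iodo-1,10-secogermacra-4,9,11(13)-trien-6,12-olide
Conditions: DDQ, CH2Cl2/pH 7 buffer, 0 °C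
Reagents that add atoms: none
Why: DDQ cleaves the electron-rich PMB ether oxidatively, and the esters, lactone and alkenyl iodide are inert.

Step 19
Reactants: 27 (3S,4Z,6R,7R,8S,9Z)-3-acetoxy-8-angeloyloxy-1-hydroxy-10-iodo-1,10-secogermacra-4,9,11(13)-trien-6,12-olide
Product: 28 (3S,4Z,6R,7R,8S,9Z)-3-acetoxy-8-angeloyloxy-10-iodo-1-oxo-1,10-secogermacra-4,9,11(13)-trien-6,12-olide
Conditions: Dess–Martin periodinane, pyridine, CH2Cl2, 0 °C to rt; used directly
Reagents that add atoms: none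
Why: Buffered Dess–Martin oxidation gives the β-acetoxy aldehyde without loss of acetic acid.

Step 20
Reactants: 28 (3S,4Z,6R,7R,8S,9Z)-3-acetoxy-8-angeloyloxy-10-iodo-1-oxo-1,10-secogermacra-4,9,11(13)-trien-6,12-olide
Product: 29 (1S,3S,4Z,6R,7R,8R,9Z)-3-acetoxy-8-angeloyloxy-1-hydroxygermacra-4,9,11(13)-trien-6,12-olide (CNP0319825.3)
Conditions: CrCl2 (20 mol%), 4-isopropyloxazolinyl aryl methanesulfonamide ligand (Kishi type, 22 mol%, the enantiomer that favours 1S), Et3N (40 mol%), NiCl2·(2,9-dimethyl-1,10-phenanthroline) (5 mol%), Mn powder, Cp2ZrCl2, LiCl, MeCN, rt, syringe-pump addition of 28 (final 2 mM)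
Reagents that add atoms: none
Why: Intramolecular Nozaki–Hiyama–Kishi coupling, in which zerovalent nickel inserts into the C10–I bond with retention of the Z geometry and the alkenylchromium adds to the C1 aldehyde; the two Z olefins and the cis lactone hold the chain ends close, and the chiral chromium complex together with the C3 acetate selects the aldehyde face to give 1S.

## Compound list

1 | but-2-yn-1-ol | CC#CCO | starting material
2 | sodium 3-methyl-2,2-bis(2-methoxyethoxy)-2,5-dihydro-1,2-oxaluminol-2-uide (cyclic alkenylaluminate, not isolated) | CC1=CCO[Al-]1(OCCOC)OCCOC.[Na+] | intermediate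
3 | (Z)-3-iodobut-2-en-1-ol | C/C(I)=C/CO | intermediate
4 | (Z)-tert-butyl[(3-iodobut-2-en-1-yl)oxy]dimethylsilane | C/C(I)=C/CO[Si](C)(C)C(C)(C)C | intermediate
5 | propane-1,3-diol | OCCCO | starting material
6 | 3-[(4-methoxybenzyl)oxy]propan-1-ol | COc1ccc(COCCCO)cc1 | intermediate
7 | 3-[(4-methoxybenzyl)oxy]propanal | COc1ccc(COCCC=O)cc1 | intermediate
8 | (3S,4Z)-6-[(tert-butyldimethylsilyl)oxy]-1-[(4-methoxybenzyl)oxy]-4-methylhex-4-en-3-ol | COc1ccc(COCC[C@H](O)/C(C)=C\CO[Si](C)(C)C(C)(C)C)cc1 | intermediate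
9 | (3S,4Z)-6-[(tert-butyldimethylsilyl)oxy]-1-[(4-methoxybenzyl)oxy]-4-methylhex-4-en-3-yl acetate | COc1ccc(COCC[C@H](OC(C)=O)/C(C)=C\CO[Si](C)(C)C(C)(C)C)cc1 | intermediate
10 | (3S,4Z)-6-hydroxy-1-[(4-methoxybenzyl)oxy]-4-methylhex-4-en-3-yl acetate (West alcohol, C1–C6) | COc1ccc(COCC[C@H](OC(C)=O)/C(C)=C\CO)cc1 | intermediate
11 | (R)-(2,2-dimethyl-1,3-dioxolan-4-yl)methanol, (R)-solketal | OC[C@@H]1COC(C)(C)O1 | starting material
12 | (S)-2,2-dimethyl-1,3-dioxolane-4-carbaldehyde | O=C[C@@H]1COC(C)(C)O1 | intermediate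
13 | (R)-4-[(Z)-2-iodoprop-1-en-1-yl]-2,2-dimethyl-1,3-dioxolane | C/C(I)=C/[C@@H]1COC(C)(C)O1 | intermediate
14 | (2R,3Z)-4-iodopent-3-ene-1,2-diol | C/C(I)=C/[C@@H](O)CO | intermediate
15 | (2R,3Z)-4-iodo-1,2-bis(triethylsilyloxy)pent-3-ene | C/C(I)=C/[C@@H](O[Si](CC)(CC)CC)CO[Si](CC)(CC)CC | intermediate
16 | (2R,3Z)-4-iodo-2-(triethylsilyloxy)pent-3-enal | C/C(I)=C/[C@@H](O[Si](CC)(CC)CC)C=O | intermediate
17 | methyl prop-2-ynoate (methyl propiolate) | C#CC(=O)OC | starting material
18 | methyl 2-(diisobutylalumanyl)prop-2-enoate (not isolated) | C=C([Al](CC(C)C)CC(C)C)C(=O)OC | intermediate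
19 | methyl 2-[(2R,3Z)-1-hydroxy-4-iodo-2-(triethylsilyloxy)pent-3-en-1-yl]prop-2-enoate, both C7 epimers | C=C(C(=O)OC)C(O)[C@H](O[Si](CC)(CC)CC)/C=C(/C)I | intermediate
20 | methyl 2-[(2R,3Z)-1-(tert-butoxycarbonyloxy)-4-iodo-2-(triethylsilyloxy)pent-3-en-1-yl]prop-2-enoate, both C7 epimers (East carbonate) | C=C(C(=O)OC)C(OC(=O)OC(C)(C)C)[C@H](O[Si](CC)(CC)CC)/C=C(/C)I | intermediate
21 | methyl (3S,4Z,6R,7R,8S,9Z)-3-acetoxy-6-hydroxy-10-iodo-1-(4-methoxybenzyloxy)-8-(triethylsilyloxy)-1,10-secogermacra-4,9,11(13)-trien-12-oate (seco hydroxy ester, not isolated) | COC(=O)C(=C)[C@H]([C@H](O)/C=C(/C)[C@@H](OC(C)=O)CCOCc1ccc(OC)cc1)[C@H](O[Si](CC)(CC)CC)/C=C(/C)I | intermediate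
22 | (3S,4Z,6R,7R,8S,9Z)-3-acetoxy-10-iodo-1-(4-methoxybenzyloxy)-8-(triethylsilyloxy)-1,10-secogermacra-4,9,11(13)-trien-6,12-olide (cis-4,5-disubstituted 3-methylenedihydrofuran-2-one) | COc1ccc(COCC[C@H](OC(C)=O)/C(C)=C\[C@H]2OC(=O)C(=C)[C@H]2[C@H](O[Si](CC)(CC)CC)/C=C(/C)I)cc1 | intermediate
23 | (3S,4Z,6R,7S,8S,9Z)-3-acetoxy-8-hydroxy-10-iodo-1-(4-methoxybenzyloxy)-1,10-secogermacra-4,9,11(13)-trien-6,12-olide | COc1ccc(COCC[C@H](OC(C)=O)/C(C)=C\[C@H]2OC(=O)C(=C)[C@H]2[C@H](O)/C=C(/C)I)cc1 | intermediate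
24 | angelic acid, (Z)-2-methylbut-2-enoic acid | C/C=C(/C)C(=O)O | starting material
25 | (Z)-2-methylbut-2-enoic 2,4,6-trichlorobenzoic anhydride (not isolated) | C/C=C(/C)C(=O)OC(=O)c1c(Cl)cc(Cl)cc1Cl | intermediate
26 | (3S,4Z,6R,7R,8S,9Z)-3-acetoxy-8-angeloyloxy-10-iodo-1-(4-methoxybenzyloxy)-1,10-secogermacra-4,9,11(13)-trien-6,12-olide | COc1ccc(COCC[C@H](OC(C)=O)/C(C)=C\[C@H]2OC(=O)C(=C)[C@H]2[C@H](OC(=O)/C(C)=C\C)/C=C(/C)I)cc1 | intermediate
27 | (3S,4Z,6R,7R,8S,9Z)-3-acetoxy-8-angeloyloxy-1-hydroxy-10-iodo-1,10-secogermacra-4,9,11(13)-trien-6,12-olide | OCC[C@H](OC(C)=O)/C(C)=C\[C@H]1OC(=O)C(=C)[C@H]1[C@H](OC(=O)/C(C)=C\C)/C=C(/C)I | intermediate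
28 | (3S,4Z,6R,7R,8S,9Z)-3-acetoxy-8-angeloyloxy-10-iodo-1-oxo-1,10-secogermacra-4,9,11(13)-trien-6,12-olide (seco aldehyde) | O=CC[C@H](OC(C)=O)/C(C)=C\[C@H]1OC(=O)C(=C)[C@H]1[C@H](OC(=O)/C(C)=C\C)/C=C(/C)I | intermediate
29 | (1S,3S,4Z,6R,7R,8R,9Z)-3-acetoxy-8-angeloyloxy-1-hydroxygermacra-4,9,11(13)-trien-6,12-olide, CNP0319825.3 | C=C1C(=O)O[C@@H]2/C=C(/C)[C@@H](OC(C)=O)C[C@H](O)/C(C)=C\[C@@H](OC(=O)/C(C)=C\C)[C@H]12 | target

## Step count and risks

Total step count: 20.
Longest linear sequence: 13 steps (11 → 29, steps 8–20). The West branch is 1 → 10 in five steps (1, 2, 5, 6, 7), with aldehyde 7 made in two side steps (3, 4).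

The three steps most likely to fail:

Step 15 (the proposed new coupling). The 1-substituted donor is hindered, monovalent iridium might insert into the C–I bond or ionise the C3 allylic acetate of 10, and the transient (Z)-enal might isomerise. The fallback uses known chemistry, sets out from 10 and 19 and comes back at 22. Alcohol 10 is oxidised with MnO2 (CH2Cl2, rt) to the enal (3S,4Z)-1-(4-methoxybenzyloxy)-4-methyl-6-oxohex-4-en-3-yl acetate F1. Alcohol 19 is converted with NBS/Me2S (CH2Cl2, 0 °C, SN2' displacement) into the allylic bromide methyl (2Z,4S,5Z)-2-(bromomethyl)-6-iodo-4-(triethylsilyloxy)hepta-2,5-dienoate F2. Indium powder in THF/H2O at rt then joins F1 and F2 in a Barbier allylation; this reaction of 2-(bromomethyl)alk-2-enoates is known to give the syn adduct and hence the cis lactone, indium leaves the alkenyl iodide alone, and attack anti to the C8 silyloxy group is expected. The product is 21, which closes to 22 with PPTS; minor diastereomers are removed by chromatography.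

Step 17 (angelate installation). The angelate may isomerise to the tiglate, and the free γ-hydroxy lactone 23 may translactonise (C8–OH onto C12) at 75 °C. The fallback sets out from 23 and comes back at 26. Alcohol 23 is esterified at 0 °C to rt (DCC, DMAP cat., CH2Cl2) with 2-[bis(2,2,2-trifluoroethoxy)phosphoryl]propanoic acid to the 8-O-{2-[bis(2,2,2-trifluoroethoxy)phosphoryl]propanoyl} ester of 23 F3. A Still–Gennari olefination of F3 with acetaldehyde (KN(SiMe3)2, 18-crown-6, THF, −78 °C) then builds the (Z)-2-methylbut-2-enoate in place and gives 26. The ester geometry then comes from the kinetic Z selectivity of the olefination and not from the integrity of angelic acid, and no heating of the hydroxy lactone is needed.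

Step 20 (macrocyclisation). Facial selectivity at C1 may be poor or wrong, and the β-acetoxy aldehyde may lose acetic acid; oligomerisation is countered by slow addition. The fallback sets out from 28 and comes back at 29. Aldehyde 28 is closed without chiral ligand (CrCl2, NiCl2 cat., DMSO/THF, rt, high dilution) to the C1-epimeric 3-acetoxy-8-angeloyloxy-1-hydroxygermacra-4,9,11(13)-trien-6,12-olides F4. Dess–Martin oxidation gives the ten-membered (Z)-enone 3-acetoxy-8-angeloyloxy-1-oxogermacra-4,9,11(13)-trien-6,12-olide F5. Reduction of F5 with catecholborane and (R)-2-methyl-CBS-oxazaborolidine (toluene, −78 °C) sets C1 by reagent-controlled 1,2-hydride delivery instead of by C–C bond formation and gives 29.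

## Further compounds

F1 | step 15 | (3S,4Z)-1-(4-methoxybenzyloxy)-4-methyl-6-oxohex-4-en-3-yl acetate | O=C/C=C(/C)[C@@H](OC(C)=O)CCOCc1ccc(OC)cc1
F2 | step 15 | methyl (2Z,4S,5Z)-2-(bromomethyl)-6-iodo-4-(triethylsilyloxy)hepta-2,5-dienoate | COC(=O)/C(CBr)=C/[C@H](O[Si](CC)(CC)CC)/C=C(/C)I
F3 | step 17 | 8-O-{2-[bis(2,2,2-trifluoroethoxy)phosphoryl]propanoyl} ester of 23 (both phosphonate α-epimers) | COc1ccc(COCC[C@H](OC(C)=O)/C(C)=C\[C@H]2OC(=O)C(=C)[C@H]2[C@H](OC(=O)C(C)P(=O)(OCC(F)(F)F)OCC(F)(F)F)/C=C(/C)I)cc1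
F4 | step 20 | (3S,4Z,6R,7R,8R,9Z)-3-acetoxy-8-angeloyloxy-1-hydroxygermacra-4,9,11(13)-trien-6,12-olide, C1 epimer mixture | C=C1C(=O)O[C@@H]2/C=C(/C)[C@@H](OC(C)=O)CC(O)/C(C)=C\[C@@H](OC(=O)/C(C)=C\C)[C@H]12
F5 | step 20 | (3S,4Z,6R,7R,8R,9Z)-3-acetoxy-8-angeloyloxy-1-oxogermacra-4,9,11(13)-trien-6,12-olide | C=C1C(=O)O[C@@H]2/C=C(/C)[C@@H](OC(C)=O)CC(=O)/C(C)=C\[C@@H](OC(=O)/C(C)=C\C)[C@H]12
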